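**Plan**

- Retrosynthetic cuts, in order: O1–C8a of ring C; C3–C4 (aldol); C4a–C4 (formyl carbon onto ring A); C8–CH2 of the lavandulyl chain; and, inside that chain, the bond from its stereocentre to the prenyl CH2.
- Forward: the lavandulyl iodide is built on an oxazolidinone and joined to ring A (bought as 2-iodoresorcinol) by Negishi coupling. Ring A is then formylated and its C8a oxygen triflated, an aldol addition brings in ring B (bought as the acetophenone) with C2 and C3, and ring C is closed last.
- Enabling feature: O1 links the aromatic carbon C8a of ring A (between C8 and C4a) to the benzylic stereocentre C2 beside the oxygenated ring B. Forming O1–C8a on palladium from a C8a triflate and the C2 alkoxide touches no bond at C2, whereas closure at O1–C2 would pass through an easily ionized benzylic carbon.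
- Stereochemistry: the lavandulyl centre comes from auxiliary-controlled alkylation (step 2). C2 comes from catalyst-controlled transfer hydrogenation of the ring B ketone (step 14) and is retained in the ring closure. C4 is carried as both epimers under a silyl cap and oxidized to the ketone at the end.

Key step: step 15

Remark on the chemistry: flavanone numbering (O1, C2, C3, C4, C4a, C5–C8, C8a) is used also for open-chain precursors. "(R)-lavandulyl" means (2R)-5-methyl-2-(prop-1-en-2-yl)hex-4-en-1-yl bound to ring A. The same spatial arrangement carries the descriptor S in compounds 7, 8, 9 and 12, because C(=O)N, CH2O, CH2I and CH2Zn outrank isopropenyl whereas CH2–aryl does not.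

**Route**

Step 1
Reactants: 1 (S)-4-benzyl-2-oxazolidinone; 2 3-methylbut-2-enoyl chloride
Product: 4 (S)-4-benzyl-3-(3-methylbut-2-enoyl)oxazolidin-2-one, via N-lithio oxazolidinone 3 (not isolated)
Conditions: n-BuLi, THF, −78 °C; then 2, −78 → 0 °C
Reagents that add atoms: none
Why: N-acylation of the lithiated auxiliary by the acid chloride (standard loading of an Evans oxazolidinone), run cold and without amine base so that no vinylketene or deconjugated acyl group forms.

Step 2
Reactants: 4 (S)-4-benzyl-3-(3-methylbut-2-enoyl)oxazolidin-2-one; 5 prenyl bromide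
Product: 7 (S)-4-benzyl-3-[(2S)-5-methyl-2-(prop-1-en-2-yl)hex-4-enoyl]oxazolidin-2-one, via sodium dienolate 6 (not isolated)
Conditions: NaN(SiMe3)2, THF, −78 °C; then 5, −78 → −40 °C
Reagents that add atoms: none
Why: Evans asymmetric alkylation in its deconjugative form: γ-deprotonation gives the chelated (Z)-dienolate, which should react at the α-carbon on the face away from the benzyl group, setting the lavandulyl stereocentre and leaving the isopropenyl group.

Step 3
Reactants: 7 (S)-4-benzyl-3-[(2S)-5-methyl-2-(prop-1-en-2-yl)hex-4-enoyl]oxazolidin-2-one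
Product: 8 (S)-lavandulol [(2S)-5-methyl-2-(prop-1-en-2-yl)hex-4-en-1-ol]
Conditions: LiBH4, MeOH, THF, 0 °C
Reagents that add atoms: none
Why: Reductive cleavage of the N-acyl oxazolidinone by borohydride gives the primary alcohol and returns the auxiliary, and the mild, weakly basic hydride should neither epimerize nor reconjugate the allylic α-centre.

Step 4
Reactants: 8 (S)-lavandulol
Product: 9 (S)-lavandulyl iodide [(2S)-1-iodo-5-methyl-2-(prop-1-en-2-yl)hex-4-ene]
Conditions: PPh3, I2, imidazole, CH2Cl2, 0 °C → rt
Reagents that add atoms: iodine, II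
Why: Appel-type iodination of a primary alcohol through its alkoxyphosphonium salt, with displacement at the CH2 carbon so that the neighbouring stereocentre is not involved.

Step 5
Reactants: 10 2-iodoresorcinol
Product: 11 2-iodo-1,3-bis(tert-butyldimethylsilyloxy)benzene
Conditions: TBSCl, imidazole, DMF, rt
Reagents that add atoms: tert-butyldimethylsilyl chloride, CC(C)(C)[Si](C)(C)Cl
Why: Routine silyl ether formation removes both acidic protons, which would otherwise quench the organozinc reagent of the next step.

Step 6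
Reactants: 9 (S)-lavandulyl iodide; 11 2-iodo-1,3-bis(tert-butyldimethylsilyloxy)benzene
Product: 13 2-[(R)-lavandulyl]-1,3-bis(tert-butyldimethylsilyloxy)benzene, via lavandulylzinc iodide 12 (not isolated)
Conditions: Zn dust, LiCl, THF, 40 °C; then 11, Pd(OAc)2 (2 mol %), SPhos (4 mol %), THF, 50 °C
Reagents that add atoms: none
Why: Zinc insertion into the primary C–I bond followed by Negishi sp3–sp2 coupling, in which the dialkylbiarylphosphine should favour reductive elimination over β-hydride elimination at the hindered arylpalladium, while the stereocentre β to zinc is never touched.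

Step 7
Reactants: 13 2-[(R)-lavandulyl]-1,3-bis(tert-butyldimethylsilyloxy)benzene
Product: 14 2-[(R)-lavandulyl]benzene-1,3-diol
Conditions: Bu4NF, AcOH, THF, 0 °C → rt
Reagents that add atoms: none
Why: Fluoride cleavage of aryl silyl ethers frees both phenols, one of which is needed to direct the formylation.

Step 8
Reactants: 14 2-[(R)-lavandulyl]benzene-1,3-diol
Product: 15 2,4-dihydroxy-3-[(R)-lavandulyl]benzaldehyde
Conditions: MgCl2, Et3N, (CH2O)n, MeCN, 80 °C; aq. HCl work-up
Reagents that add atoms: paraformaldehyde (formaldehyde), C=O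
Why: Magnesium-phenoxide-directed ortho-formylation (Casnati–Skattebøl type) under non-acidic conditions that spare the alkenes; the two open ortho positions are equivalent by symmetry and the first aldehyde deactivates the ring towards a second one.

Step 9
Reactants: 15 2,4-dihydroxy-3-[(R)-lavandulyl]benzaldehyde
Product: 16 2-hydroxy-3-[(R)-lavandulyl]-4-(triisopropylsilyloxy)benzaldehyde
Conditions: TIPSCl, imidazole, CH2Cl2, 0 °C
Reagents that add atoms: triisopropylsilyl chloride, CC(C)[Si](Cl)(C(C)C)C(C)C
Why: Regioselective silylation of the 4-hydroxyl, which is the more acidic one and is not held in the hydrogen bond that ties the 2-hydroxyl to the aldehyde.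

Step 10
Reactants: 16 2-hydroxy-3-[(R)-lavandulyl]-4-(triisopropylsilyloxy)benzaldehyde
Product: 17 6-formyl-2-[(R)-lavandulyl]-3-(triisopropylsilyloxy)phenyl trifluoromethanesulfonate
Conditions: Tf2O, pyridine, CH2Cl2, −78 → 0 °C
Reagents that add atoms: trifluoromethanesulfonic anhydride, O=S(=O)(OS(=O)(=O)C(F)(F)F)C(F)(F)F
Why: O-sulfonylation of the remaining phenol turns the future C8a–O bond into the site of oxidative addition, and the electrophile does not react with the isolated alkenes at low temperature.

Step 11
Reactants: 18 1-(4-hydroxy-2-methoxyphenyl)ethanone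
Product: 19 1-[2-methoxy-4-(triisopropylsilyloxy)phenyl]ethanone
Conditions: TIPSCl, imidazole, DMF, rt
Reagents that add atoms: triisopropylsilyl chloride, CC(C)[Si](Cl)(C(C)C)C(C)C
Why: Silyl ether formation masks the ring B phenol with a group robust enough for enolate chemistry and for the basic coupling later.

Step 12
Reactants: 19 1-[2-methoxy-4-(triisopropylsilyloxy)phenyl]ethanone; 17 6-formyl-2-[(R)-lavandulyl]-3-(triisopropylsilyloxy)phenyl trifluoromethanesulfonate
Product: 21 6-{1-hydroxy-3-[2-methoxy-4-(triisopropylsilyloxy)phenyl]-3-oxopropyl}-2-[(R)-lavandulyl]-3-(triisopropylsilyloxy)phenyl trifluoromethanesulfonate (both epimers at C4), via lithium enolate 20 (not isolated)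
Conditions: LiN(SiMe3)2, THF, −78 °C; then 17, −78 °C; AcOH quench at −78 °C
Reagents that add atoms: none
Why: Directed aldol addition of a preformed lithium enolate to a non-enolizable aldehyde forms C3–C4; the cold acidic quench should forestall retro-aldol, dehydration and attack of the aldolate on the neighbouring sulfonate, and the new C4 carbinol may form as both epimers because it is oxidized later.

Step 13
Reactants: 21 β-hydroxy ketone (both epimers at C4)
Product: 22 6-{3-[2-methoxy-4-(triisopropylsilyloxy)phenyl]-3-oxo-1-(triethylsilyloxy)propyl}-2-[(R)-lavandulyl]-3-(triisopropylsilyloxy)phenyl trifluoromethanesulfonate (both epimers at C4)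
Conditions: Et3SiOTf, 2,6-lutidine, CH2Cl2, −78 °C
Reagents that add atoms: triethylsilyl trifluoromethanesulfonate, CC[Si](CC)(CC)OS(=O)(=O)C(F)(F)F
Why: Silylation of the hindered benzylic alcohol with a silyl triflate and a non-nucleophilic base caps the C4 oxygen, so that later only the C2 hydroxyl can bind palladium and no alkoxide sits next to the aryl triflate.

Step 14
Reactants: 22 silyl-capped ketone (both epimers at C4)
Product: 23 6-{(3S)-3-hydroxy-3-[2-methoxy-4-(triisopropylsilyloxy)phenyl]-1-(triethylsilyloxy)propyl}-2-[(R)-lavandulyl]-3-(triisopropylsilyloxy)phenyl trifluoromethanesulfonate (2S in flavan numbering; both epimers at C4)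
Conditions: RuCl(p-cymene)[(S,S)-TsDPEN] (2 mol %), HCO2H–Et3N (1:1), CH2Cl2, 30 °C
Reagents that add atoms: none
Why: Noyori-type asymmetric transfer hydrogenation of an aryl alkyl ketone, in which the (S,S) catalyst should deliver hydride to the Re face and give the S carbinol by analogy with acetophenone; the amine-rich formate medium should leave alkenes, triflate and silyl ethers alone.

Step 15
Reactants: 23 (2S)-hydroxy triflate (both epimers at C4)
Product: 24 (2S)-2-[2-methoxy-4-(triisopropylsilyloxy)phenyl]-8-[(R)-lavandulyl]-4-(triethylsilyloxy)-7-(triisopropylsilyloxy)chromane (both epimers at C4)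
Conditions: Pd(OAc)2 (5 mol %), t-BuXPhos (7.5 mol %), K3PO4, toluene, 80 °C
Reagents that add atoms: none
Why: Zerovalent palladium, formed in the flask from Pd(OAc)2 and the bulky biaryl di-tert-butylphosphine, inserts into the C8a–O bond of the triflate; the only free hydroxyl, at C2, then replaces triflate on divalent palladium with the help of K3PO4 to give a seven-membered oxapalladacycle, and C–O reductive elimination forms O1–C8a. The closest known reaction type is the palladium-catalysed intramolecular etherification of aryl halides and sulfonates with secondary alcohols (Buchwald–Hartwig etherification), which gives 2-substituted chromans without loss of configuration at the carbinol carbon. Ring C closes as a six-membered pyran by bond formation between the tethered alkoxide oxygen and the arene carbon in the reductive elimination. No stereocentre is created: C2 keeps its S configuration because none of its bonds is made or broken, and the lavandulyl centre is remote. The step needs C–O reductive elimination to outrun β-hydride elimination of the C2 alkoxide and needs the triflate to survive the base; the hindered electron-rich ligand, the two ortho substituents at C8a that speed reductive elimination, the silyl cap on the C4 oxygen (one alkoxide only, no five-membered chelate) and the weak, insoluble phosphate base should secure this.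

Step 16
Reactants: 24 (2S)-flavan 4-triethylsilyl ether (both epimers at C4)
Product: 25 (2S)-2-[2-methoxy-4-(triisopropylsilyloxy)phenyl]-8-[(R)-lavandulyl]-7-(triisopropylsilyloxy)chroman-4-ol (both epimers at C4)
Conditions: AcOH–THF–H2O (3:1:1), rt
Reagents that add atoms: none
Why: Mild acidic hydrolysis of a silyl ether should cleave the secondary triethylsilyl ether while the two aryl triisopropylsilyl ethers and both alkenes stay, and C2 is not involved.

Step 17
Reactants: 25 (2S)-flavan-4-ol (both epimers at C4)
Product: 26 (2S)-2-[2-methoxy-4-(triisopropylsilyloxy)phenyl]-8-[(R)-lavandulyl]-7-(triisopropylsilyloxy)chroman-4-one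
Conditions: Dess–Martin periodinane, CH2Cl2, 0 °C → rt
Reagents that add atoms: none
Why: Dess–Martin oxidation of the secondary benzylic alcohol merges both C4 epimers into the ketone under near-neutral conditions that should not open ring C.

Step 18
Reactants: 26 bis-silylated flavanone
Product: 27 alopecurone G
Conditions: Bu4NF, AcOH, THF, 0 °C
Reagents that add atoms: none
Why: Fluoride cleavage of the two aryl silyl ethers, buffered with acetic acid so that no free phenoxide can trigger the retro-oxa-Michael ring opening that would racemize C2.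

**Compound list**

1 | (S)-4-benzyl-2-oxazolidinone | O=C1N[C@@H](Cc2ccccc2)CO1 | starting material
2 | 3-methylbut-2-enoyl chloride | CC(C)=CC(=O)Cl | starting material
3 | N-lithio (S)-4-benzyl-2-oxazolidinone | O=C1N([Li])[C@@H](Cc2ccccc2)CO1 | intermediate
4 | (S)-4-benzyl-3-(3-methylbut-2-enoyl)oxazolidin-2-one | CC(C)=CC(=O)N1[C@@H](Cc2ccccc2)COC1=O | intermediate
5 | prenyl bromide | CC(C)=CCBr | starting material
6 | sodium (Z)-dienolate of 4 | C=C(C)/C=C(\[O-])N1[C@@H](Cc2ccccc2)COC1=O.[Na+] | intermediate
7 | (S)-4-benzyl-3-[(2S)-5-methyl-2-(prop-1-en-2-yl)hex-4-enoyl]oxazolidin-2-one | C=C(C)[C@H](CC=C(C)C)C(=O)N1[C@@H](Cc2ccccc2)COC1=O | intermediate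
8 | (S)-lavandulol, (2S)-5-methyl-2-(prop-1-en-2-yl)hex-4-en-1-ol | C=C(C)[C@H](CC=C(C)C)CO | intermediate
9 | (S)-lavandulyl iodide, (2S)-1-iodo-5-methyl-2-(prop-1-en-2-yl)hex-4-ene | C=C(C)[C@H](CC=C(C)C)CI | intermediate
10 | 2-iodoresorcinol | Oc1cccc(O)c1I | starting material
11 | 2-iodo-1,3-bis(tert-butyldimethylsilyloxy)benzene | CC(C)(C)[Si](C)(C)Oc1cccc(O[Si](C)(C)C(C)(C)C)c1I | intermediate
12 | [(2S)-5-methyl-2-(prop-1-en-2-yl)hex-4-en-1-yl]zinc iodide | C=C(C)[C@H](CC=C(C)C)C[Zn]I | intermediate
13 | 2-[(R)-lavandulyl]-1,3-bis(tert-butyldimethylsilyloxy)benzene | C=C(C)[C@H](CC=C(C)C)Cc1c(O[Si](C)(C)C(C)(C)C)cccc1O[Si](C)(C)C(C)(C)C | intermediate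
14 | 2-[(R)-lavandulyl]benzene-1,3-diol | C=C(C)[C@H](CC=C(C)C)Cc1c(O)cccc1O | intermediate
15 | 2,4-dihydroxy-3-[(R)-lavandulyl]benzaldehyde | C=C(C)[C@H](CC=C(C)C)Cc1c(O)ccc(C=O)c1O | intermediate
16 | 2-hydroxy-3-[(R)-lavandulyl]-4-(triisopropylsilyloxy)benzaldehyde | C=C(C)[C@H](CC=C(C)C)Cc1c(O[Si](C(C)C)(C(C)C)C(C)C)ccc(C=O)c1O | intermediate
17 | 6-formyl-2-[(R)-lavandulyl]-3-(triisopropylsilyloxy)phenyl trifluoromethanesulfonate | C=C(C)[C@H](CC=C(C)C)Cc1c(O[Si](C(C)C)(C(C)C)C(C)C)ccc(C=O)c1OS(=O)(=O)C(F)(F)F | intermediate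
18 | 1-(4-hydroxy-2-methoxyphenyl)ethanone | CC(=O)c1ccc(O)cc1OC | starting material
19 | 1-[2-methoxy-4-(triisopropylsilyloxy)phenyl]ethanone | CC(=O)c1ccc(O[Si](C(C)C)(C(C)C)C(C)C)cc1OC | intermediate
20 | lithium enolate of 19 | C=C(O[Li])c1ccc(O[Si](C(C)C)(C(C)C)C(C)C)cc1OC | intermediate
21 | 6-{1-hydroxy-3-[2-methoxy-4-(triisopropylsilyloxy)phenyl]-3-oxopropyl}-2-[(R)-lavandulyl]-3-(triisopropylsilyloxy)phenyl trifluoromethanesulfonate, both epimers at C4 | C=C(C)[C@H](CC=C(C)C)Cc1c(O[Si](C(C)C)(C(C)C)C(C)C)ccc(C(O)CC(=O)c2ccc(O[Si](C(C)C)(C(C)C)C(C)C)cc2OC)c1OS(=O)(=O)C(F)(F)F | intermediate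
22 | 4-O-triethylsilyl ether of 21, both epimers at C4 | C=C(C)[C@H](CC=C(C)C)Cc1c(O[Si](C(C)C)(C(C)C)C(C)C)ccc(C(O[Si](CC)(CC)CC)CC(=O)c2ccc(O[Si](C(C)C)(C(C)C)C(C)C)cc2OC)c1OS(=O)(=O)C(F)(F)F | intermediate
23 | 6-{(3S)-3-hydroxy-3-[2-methoxy-4-(triisopropylsilyloxy)phenyl]-1-(triethylsilyloxy)propyl}-2-[(R)-lavandulyl]-3-(triisopropylsilyloxy)phenyl trifluoromethanesulfonate, both epimers at C4 (precursor of the key step) | C=C(C)[C@H](CC=C(C)C)Cc1c(O[Si](C(C)C)(C(C)C)C(C)C)ccc(C(O[Si](CC)(CC)CC)C[C@H](O)c2ccc(O[Si](C(C)C)(C(C)C)C(C)C)cc2OC)c1OS(=O)(=O)C(F)(F)F | intermediate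
24 | (2S)-2-[2-methoxy-4-(triisopropylsilyloxy)phenyl]-8-[(R)-lavandulyl]-4-(triethylsilyloxy)-7-(triisopropylsilyloxy)chromane, both epimers at C4 (product of the key step) | C=C(C)[C@H](CC=C(C)C)Cc1c(O[Si](C(C)C)(C(C)C)C(C)C)ccc2c1O[C@H](c1ccc(O[Si](C(C)C)(C(C)C)C(C)C)cc1OC)CC2O[Si](CC)(CC)CC | intermediate
25 | (2S)-2-[2-methoxy-4-(triisopropylsilyloxy)phenyl]-8-[(R)-lavandulyl]-7-(triisopropylsilyloxy)chroman-4-ol, both epimers at C4 | C=C(C)[C@H](CC=C(C)C)Cc1c(O[Si](C(C)C)(C(C)C)C(C)C)ccc2c1O[C@H](c1ccc(O[Si](C(C)C)(C(C)C)C(C)C)cc1OC)CC2O | intermediate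
26 | (2S)-2-[2-methoxy-4-(triisopropylsilyloxy)phenyl]-8-[(R)-lavandulyl]-7-(triisopropylsilyloxy)chroman-4-one | C=C(C)[C@H](CC=C(C)C)Cc1c(O[Si](C(C)C)(C(C)C)C(C)C)ccc2c1O[C@H](c1ccc(O[Si](C(C)C)(C(C)C)C(C)C)cc1OC)CC2=O | intermediate
27 | alopecurone G, (2S)-7-hydroxy-2-(4-hydroxy-2-methoxyphenyl)-8-[(2R)-5-methyl-2-(prop-1-en-2-yl)hex-4-en-1-yl]chroman-4-one | C=C(C)[C@H](CC=C(C)C)Cc1c(O)ccc2c1O[C@H](c1ccc(O)cc1OC)CC2=O | target

**Step count**

Total: 18 steps. Longest linear sequence: 16 steps (steps 1–4, 6–10 and 12–18); steps 5 and 11 are single-step side branches.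

**Steps most likely to fail**

1. Step 15 (ring closure on palladium). The palladium alkoxide may undergo β-hydride elimination, which would return the C2 ketone and a reduced arene. Oxidative addition at the doubly ortho-substituted C8a may also be slow, and the base may cleave the S–O bond of the triflate. The fallback closes ring C at the other C–O bond by a Mitsunobu reaction with inversion, which needs the C2 epimer and a free phenol. It sets out from phenol 16 and comes back to the route at 24. O-Allylation of 16 (allyl bromide, K2CO3, DMF) should give 2-allyloxy-3-[(R)-lavandulyl]-4-(triisopropylsilyloxy)benzaldehyde F1. Aldol addition of enolate 20 to it should give the allyl-protected β-hydroxy ketone F2, and Et3SiOTf with 2,6-lutidine its triethylsilyl ether F3. Transfer hydrogenation with RuCl(p-cymene)[(R,R)-TsDPEN] should then give the (2R)-carbinol F4, and Pd(PPh3)4 with morpholine should remove the allyl group to give the (2R)-hydroxy phenol F5. Treatment of F5 with PPh3 and diisopropyl azodicarboxylate in THF at 0 °C should form O1–C2 by SN2 displacement with inversion and so deliver 24. The weakness of this detour is possible ionization at C2 beside the electron-rich ring B, which is why it is only the reserve.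

2. Step 6 (Negishi coupling). Coupling at the iodide flanked by two silyloxy groups may be slow, so that β-hydride elimination and protodemetalation of the β-branched alkylzinc take over. The fallback reverses the polarity and uses no palladium; it sets out from 10 and 9 and comes back at resorcinol 14. Compound 10 is protected (MOMCl, iPr2NEt, CH2Cl2) as 2-iodo-1,3-bis(methoxymethoxy)benzene F6. Iodine–lithium exchange (t-BuLi, THF, −78 °C) gives 2,6-bis(methoxymethoxy)phenyllithium F7, which cannot undergo silyl migration. Alkylation with iodide 9 in THF–DMPU (−78 °C → rt) should give 2-[(R)-lavandulyl]-1,3-bis(methoxymethoxy)benzene F8. The acetals are then removed without protic acid (Me3SiOTf, 2,2'-bipyridyl, CH2Cl2, then water) to give 14.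

3. Step 8 (formylation of the free resorcinol). The doubly activated ring may be formylated twice or condense with formaldehyde to methylene-bridged products, or an unreactive magnesium bis-phenoxide may precipitate. The fallback changes the order so that a mono-phenol is formylated; it sets out from 14 and comes back at 16, bypassing 15. Monosilylation of 14 (TIPSCl, one equivalent, imidazole, CH2Cl2, with diol and bis-ether recycled) should give 2-[(R)-lavandulyl]-3-(triisopropylsilyloxy)phenol F9. Its MgCl2/Et3N/paraformaldehyde formylation can occur only at the single open position ortho to the one free phenol and should give 16 directly.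

**Further compounds**

F1 | step 15 | 2-allyloxy-3-[(R)-lavandulyl]-4-(triisopropylsilyloxy)benzaldehyde | C=C(C)[C@H](CC=C(C)C)Cc1c(O[Si](C(C)C)(C(C)C)C(C)C)ccc(C=O)c1OCC=C
F2 | step 15 | 1-{2-allyloxy-3-[(R)-lavandulyl]-4-(triisopropylsilyloxy)phenyl}-1-hydroxy-3-[2-methoxy-4-(triisopropylsilyloxy)phenyl]propan-3-one, both epimers at C4 | C=C(C)[C@H](CC=C(C)C)Cc1c(O[Si](C(C)C)(C(C)C)C(C)C)ccc(C(O)CC(=O)c2ccc(O[Si](C(C)C)(C(C)C)C(C)C)cc2OC)c1OCC=C
F3 | step 15 | 4-O-triethylsilyl ether of F2, both epimers at C4 | C=C(C)[C@H](CC=C(C)C)Cc1c(O[Si](C(C)C)(C(C)C)C(C)C)ccc(C(O[Si](CC)(CC)CC)CC(=O)c2ccc(O[Si](C(C)C)(C(C)C)C(C)C)cc2OC)c1OCC=C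
F4 | step 15 | (1R)-3-{2-allyloxy-3-[(R)-lavandulyl]-4-(triisopropylsilyloxy)phenyl}-1-[2-methoxy-4-(triisopropylsilyloxy)phenyl]-3-(triethylsilyloxy)propan-1-ol with R at the ring B carbinol (2R in flavan numbering), both epimers at C4 | C=C(C)[C@H](CC=C(C)C)Cc1c(O[Si](C(C)C)(C(C)C)C(C)C)ccc(C(O[Si](CC)(CC)CC)C[C@@H](O)c2ccc(O[Si](C(C)C)(C(C)C)C(C)C)cc2OC)c1OCC=C
F5 | step 15 | 6-{(3R)-3-hydroxy-3-[2-methoxy-4-(triisopropylsilyloxy)phenyl]-1-(triethylsilyloxy)propyl}-2-[(R)-lavandulyl]-3-(triisopropylsilyloxy)phenol, both epimers at C4 | C=C(C)[C@H](CC=C(C)C)Cc1c(O[Si](C(C)C)(C(C)C)C(C)C)ccc(C(O[Si](CC)(CC)CC)C[C@@H](O)c2ccc(O[Si](C(C)C)(C(C)C)C(C)C)cc2OC)c1O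
F6 | step 6 | 2-iodo-1,3-bis(methoxymethoxy)benzene | COCOc1cccc(OCOC)c1I
F7 | step 6 | 2,6-bis(methoxymethoxy)phenyllithium | COCOc1cccc(OCOC)c1[Li]
F8 | step 6 | 2-[(R)-lavandulyl]-1,3-bis(methoxymethoxy)benzene | C=C(C)[C@H](CC=C(C)C)Cc1c(OCOC)cccc1OCOC
F9 | step 8 | 2-[(R)-lavandulyl]-3-(triisopropylsilyloxy)phenol | C=C(C)[C@H](CC=C(C)C)Cc1c(O[Si](C(C)C)(C(C)C)C(C)C)cccc1O
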